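## Structural features

The target is an achiral diaryl ether: two benzene rings joined by one oxygen between C6 of ring A and C1' of ring B, with no stereocentre and no stereogenic double bond, so no stereocentres stand next to each other. Ring A carries on four neighbouring carbons, in order, the aryloxy group (C6), the carboxylic acid (C1), a phenol (C2) and the prenyl chain (C3); C4 and C5 are CH. Ring B carries the ether oxygen at C1' between a phenol (C2') and a hydroxymethyl group (C6'), with a methyl group at C4'. The ether oxygen therefore has three ortho substituents, and this is the real difficulty: coupling a 2,6-disubstituted phenol with an ortho-substituted, electron-rich aryl partner is unreliable. The fragile groups are: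

- the prenyl alkene next to the C2 phenol, which acid closes to a 2,2-dimethylchroman;
- the 2,6-dioxygenated benzoic acid, which can decarboxylate in hot acid;
- the benzylic alcohol;
- the acid and the C2' phenol together, which can form a seven-membered aryl lactone.

The plan uses the fact that C1, C2, C3 and C4 of ring A (carboxyl, oxygen, prenyl, hydrogen) reproduce C3 to C6 of a 3-alkoxycarbonyl-4-acyloxy-5-prenyl-2-pyrone, and that C5–C6 with its aryloxy group is an aryl ethynyl ether. Ring A is thus grown on an oxygen that ring B already carries, and the crowded C–O bond is never made by coupling.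

## Logic of the disconnections

23 to 22: no skeletal bond is cut, only the acyl C–O bond of the pivalate and the C–O bond of the methyl ester. Both groups are kept to the end so that the acid and the C2 phenol stay masked through all earlier steps. The demand on the forward step is hydrolysis of a benzoate with two ortho substituents.

22 to 21: the two O–CH2 acetal bonds on ring B are cut. The acetals are removed before the hydrolysis, not after it, so the acid step meets a ring A whose C2 oxygen is still acylated and cannot add to the prenyl alkene. The forward step needs an acid mild enough for the alkene and the benzylic alcohol.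

21 to 9 and 19: ring A is cut at C4–C5 and at C6–C1. This returns 9, which holds four ring carbons with all three substituents, and 19, which holds two carbons and the ether oxygen; a one-carbon lactone bridge is present in 20 and is lost as gas. The gain is large: the hindered ether bond is inherited from a phenol, and ring A arrives at the arene oxidation level. The forward step must control regiochemistry and must be faster than decomposition of 19.

19 to 17 (via 18): the triple bond is traced to a dichloroalkene, restoring two C–Cl bonds. This hides the sensitive alkyne until the step before it is used. The demand is that an alkyllithium attacks the vinyl chloride faster than it metalates next to the acetal oxygens.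

17 to 16 to 15: the benzylic O–CH2 acetal bond is cut and the alcohol is taken back to an aldehyde. The aldehyde is wanted earlier because it differentiates the two ring oxygens. The forward steps are routine.

15 to 13 and 14: the O–C(vinyl) bond is cut. Placing this cut at the aldehyde stage caps the C1' oxygen before any second hydroxyl exists, so phenol and benzylic alcohol never have to be told apart. The demand is addition of a hindered, formyl-substituted phenoxide to 14.

13 to 12 to 11 to 10: the acetal O–C bond on the C2' oxygen, the O–CH3 bond and the aryl–CHO bond are cut in turn. 10 already has the oxygen pattern and the methyl group of ring B. The demands are ortho-selective formylation and selective protection of one of two phenols.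

9 to 8: the acyl C–O bond at O4 is cut. The forward acylation must go on the ring oxygen at C4.

8 to 4 and 5 (via 6 and 7): the ring is cut at the lactone O1–C2 bond and at C3–C4. 5 supplies C2, C3 and the ester; 4 supplies C4, C5 with the prenyl group, and C6 as a masked aldehyde. The forward step needs C-acylation of 5 and ring closure under acid that spares the alkene.

4 to 3 to 1 and 2: the ester C–O bond and then the C–C bond between the α-carbon and the allylic CH2 are cut. Two simple commercial pieces result. The enolate must be alkylated before it eliminates methoxide.

## Other disconnections considered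

Alternative 1: Ring B is made last.
- Cut and key step: C4'–C5' and C1'–C6' of ring B are cut, giving the aryloxymethyl ynone A1 (an ordinary alkyl aryl ether of a ring A phenol) and methyl pyruvate A2. The enolate of A2 would add in conjugate fashion to the alkyne terminus of A1; the aryloxy-bearing CH2 would close onto the keto group of the A2 unit in an aldol step; loss of water and tautomerization should give the phenol ester A3.
- In favour: the hindered ether bond is not made by coupling, no ynol ether is handled and nothing is heated. On robustness of the partners and mildness of the ring-forming step this alternative is better than the chosen plan.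
- Against: A3 has hydrogen at C1 of ring A and carries the future hydroxymethyl carbon of ring B as an ester. The ring A carboxyl must still be introduced by lithiation between the two ring A oxygens and carboxylation, after the ring B ester has been reduced and protected. The phenol behind A1 needs a regioselective prenylation of a resorcinol derivative. A2 self-condenses easily under enolization, and the conjugate adduct must reach the alkene geometry that allows the aldol closure.
- Comparison: on structure, both plans fix the substitution pattern of the new ring by polarity of the partners and are equal there. On mechanism, this is a stepwise ionic cascade against a pericyclic pair of steps. On step economy the chosen plan is ahead: about five functional-group steps would follow A3, against two after 21.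

Alternative 2: Ring A is again built on an ynol ether of ring B, but from a four-carbon ketene precursor.
- Cut and key step: C1–C2 and C5–C6 are cut and C2–C3 is re-formed, giving the cyclobutenone A4 and the internal ynol ether A5. The alkyne terminus of A5 must carry the silyloxymethyl group that becomes the C1 substituent; the terminal ynol ether 19 would leave C1 unsubstituted. On heating, A4 should open to a vinylketene, add to A5 in a [2+2] step, open again and close by 6π electrocyclization to the phenol A6.
- In favour: benzannulations of this type with alkoxy and silyloxy alkynes are well established. The regiochemistry (ynol ether oxygen meta to the new hydroxyl, alkyne substituent between them) is the one needed, and the C2 phenol appears free. On precedent for an ynol ether as reaction partner this alternative is at least the equal of the chosen plan.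
- Against: C1 arrives at the alcohol oxidation level. Two oxidations would be needed on an electron-rich ring with a free ortho-prenyl phenol and a trisubstituted alkene, which means phenol protection, desilylation, two oxidations and deprotection. A4 is strained and base-sensitive and needs its own multistep preparation. The vinylketene from A4 has the prenyl alkene within reach for an internal [2+2] reaction.
- Comparison: on structure, both use the same ring B branch up to 18. On mechanism, both are thermal and neutral. On step economy the chosen plan is better by roughly four to five steps, because C1 enters as an ester at the correct oxidation level.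

Alternative 3: No ring is formed; the two bonds cut are O–C6 and C1–carboxyl.
- Cut and key step: the ortho-silyl aryl triflate A7, the ring B phenol A8 as its potassium salt and carbon dioxide A9 would be combined. Fluoride should release the 3-alkoxyaryne from A7, the phenoxide should add at C6 (the aryne carbon remote from the acetal oxygen), and the C1 aryl anion should be trapped by A9 to give the acid A10.
- In favour: it is the most convergent plan, it sets both bonds of the crowded region in one step, and one deprotection separates A10 from the target. On convergence and on steps after the key step this alternative is better than the chosen plan. The regiochemistry rests on the usual bias of 3-alkoxyarynes, so the two plans are equal on that point.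
- Against: the nucleophile is a phenoxide with two ortho substituents. The aryl anion is protonated by any phenol present as easily as it is carboxylated, which would give the ether without the carboxyl. A9 ties up the phenoxide reversibly as a carbonate, and the aryne can undergo an ene reaction with a prenyl alkene of a second molecule. A7 needs a regiocontrolled synthesis of five or more steps, and A8 needs a phenol to be differentiated from a benzylic alcohol. A10 carries the C2 oxygen as an acetal, so its last step exposes the ortho-prenyl phenol and the salicylic acid to acid.
- Comparison: on structure, this plan must make the crowded C–O bond intermolecularly, which the chosen plan avoids. On mechanism, three species must react in the right order in one flask, against a two-component cycloaddition. On step economy the totals should be similar, with more risk concentrated in one step.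

Key step: step 12

Remark: the target has no stereocentre; 3, 4, 6, 7 and 20 are racemic, and their stereocentres disappear in 8 and 21.

## Steps

Step 1
Reactants: 1 methyl 3,3-dimethoxypropanoate; 2 1-bromo-3-methylbut-2-ene (prenyl bromide)
Product: 3 methyl 2-(dimethoxymethyl)-5-methylhex-4-enoate (racemic)
Conditions: LiN(i-Pr)2, THF, −78 °C; then 2, DMPU, −78 → −30 °C
Reagents that add atoms: none
Why: Alkylation of a kinetic lithium ester enolate by SN2 at the primary carbon of a reactive allylic bromide; low temperature and DMPU should let alkylation outrun β-elimination of methoxide. The α-stereocentre is formed racemic and is erased when this carbon becomes C5 of the pyrone.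

Step 2
Reactants: 3 methyl 2-(dimethoxymethyl)-5-methylhex-4-enoate
Product: 4 2-(dimethoxymethyl)-5-methylhex-4-enoic acid (racemic)
Conditions: LiOH·H2O, THF/MeOH/H2O, rt; then cold 1 M HCl to pH 4
Reagents that add atoms: lithium hydroxide, [Li+].[OH-]
Why: Saponification of an unhindered methyl ester; the dimethyl acetal is stable to hydroxide, and acidification is stopped at pH 4 in the cold so that it survives.

Step 3
Reactants: 4 2-(dimethoxymethyl)-5-methylhex-4-enoic acid; 5 dimethyl malonate
Product: 8 methyl 4-hydroxy-5-(3-methylbut-2-en-1-yl)-2-oxo-2H-pyran-3-carboxylate, via acyl imidazolide 6 (not isolated), via acylmalonate 7 (not isolated)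
Conditions: 1,1'-carbonyldiimidazole, THF, rt; then 5, MgCl2, Et3N, MeCN, rt → 45 °C; then 2 M HCl aq, THF, rt → 40 °C
Reagents that add atoms: water, O
Why: Activation without HCl keeps the acetal intact, and magnesium-mediated C-acylation of malonate under soft enolization (a Claisen-type acylation) gives the acylmalonate. Dilute acid then unmasks the aldehyde, whose enol oxygen lactonizes onto one malonate ester, the usual closure of 3,5-dioxo esters to 4-hydroxy-2-pyrones. The acid is kept dilute and warm at most, so the enol hydroxyl does not add to the prenyl alkene.

Step 4
Reactants: 8 methyl 4-hydroxy-5-(3-methylbut-2-en-1-yl)-2-oxo-2H-pyran-3-carboxylate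
Product: 9 methyl 4-[(2,2-dimethylpropanoyl)oxy]-5-(3-methylbut-2-en-1-yl)-2-oxo-2H-pyran-3-carboxylate
Conditions: pivaloyl chloride, Et3N, DMAP (cat.), CH2Cl2, 0 °C
Reagents that add atoms: pivaloyl chloride, CC(C)(C)C(=O)Cl
Why: O-acylation of the acidic 4-hydroxy-2-pyrone enol; the 4-O-acyl isomer keeps the conjugated 2-pyrone and is the stable product. The pivalate removes the acidic proton that would destroy the ynol ether, weakens donation from O4 into the diene, resists acyl transfer, and later masks the C2 phenol of ring A.

Step 5
Reactants: 10 creosol (2-methoxy-4-methylphenol)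
Product: 11 2-hydroxy-3-methoxy-5-methylbenzaldehyde
Conditions: MgCl2, Et3N, (CH2O)n, MeCN, reflux; then 1 M HCl
Reagents that add atoms: paraformaldehyde (as formaldehyde), C=O
Why: Magnesium phenoxide-directed ortho-formylation (Casnati–Skattebøl); the only free ortho position is C6, so a single regioisomer is expected.

Step 6
Reactants: 11 2-hydroxy-3-methoxy-5-methylbenzaldehyde
Product: 12 2,3-dihydroxy-5-methylbenzaldehyde
Conditions: BBr3, CH2Cl2, −78 → 0 °C; then H2O
Reagents that add atoms: none
Why: Lewis acid cleavage of an aryl methyl ether; kept at or below 0 °C the formyl group should only be complexed, not brominated.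

Step 7
Reactants: 12 2,3-dihydroxy-5-methylbenzaldehyde
Product: 13 2-hydroxy-3-(methoxymethoxy)-5-methylbenzaldehyde
Conditions: NaH (2.2 equiv), DMF, 0 °C; then MOMCl (1.0 equiv), 0 °C → rt; then NH4Cl aq
Reagents that add atoms: chloromethyl methyl ether, COCCl
Why: Regioselective O-alkylation of a dianion: the 2-phenoxide is delocalized into and chelated with the formyl group, so the 3-phenoxide is the more nucleophilic oxygen and takes the single equivalent of electrophile.

Step 8
Reactants: 13 2-hydroxy-3-(methoxymethoxy)-5-methylbenzaldehyde; 14 trichloroethylene
Product: 15 2-{[(E)-1,2-dichloroethenyl]oxy}-3-(methoxymethoxy)-5-methylbenzaldehyde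
Conditions: 14 (2 equiv), K2CO3, DMF, 70 °C
Reagents that add atoms: none
Why: Base eliminates HCl from trichloroethylene to give dichloroacetylene in low concentration; the phenoxide adds and anti protonation gives the (E)-dichlorovinyl ether, the standard entry to aryl ynol ethers. Doing this at the aldehyde stage caps the C1' oxygen before the benzylic alcohol exists.

Step 9
Reactants: 15 2-{[(E)-1,2-dichloroethenyl]oxy}-3-(methoxymethoxy)-5-methylbenzaldehyde
Product: 16 [2-{[(E)-1,2-dichloroethenyl]oxy}-3-(methoxymethoxy)-5-methylphenyl]methanol
Conditions: NaBH4, MeOH, 0 °C
Reagents that add atoms: none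
Why: Borohydride reduction of an aryl aldehyde; the dichlorovinyl ether and the acetal are inert to it.

Step 10
Reactants: 16 [2-{[(E)-1,2-dichloroethenyl]oxy}-3-(methoxymethoxy)-5-methylphenyl]methanol
Product: 17 2-{[(E)-1,2-dichloroethenyl]oxy}-1-(methoxymethoxy)-3-[(methoxymethoxy)methyl]-5-methylbenzene
Conditions: MOMCl, i-Pr2NEt, CH2Cl2, 0 °C → rt
Reagents that add atoms: chloromethyl methyl ether, COCCl
Why: O-alkylation of the only free hydroxyl with an α-chloro ether (Williamson-type acetal formation); no selectivity question arises.

Step 11
Reactants: 17 2-{[(E)-1,2-dichloroethenyl]oxy}-1-(methoxymethoxy)-3-[(methoxymethoxy)methyl]-5-methylbenzene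
Product: 19 2-(ethynyloxy)-1-(methoxymethoxy)-3-[(methoxymethoxy)methyl]-5-methylbenzene, via lithium alkynyl ether 18 (not isolated)
Conditions: n-BuLi (2.2 equiv), THF, −78 → −40 °C; then MeOH, −78 °C; cold NaHCO3 aq work-up; used at once
Reagents that add atoms: none
Why: Deprotonation of the vinyl CH, β-elimination of LiCl to the chloroalkynyl ether and chlorine–lithium exchange give the lithium acetylide, which is protonated cold. These steps are fast at −78 °C, so metalation next to the acetal oxygens should not compete; the two ortho substituents shield the ynol ether from self-reaction.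

Step 12
Reactants: 9 methyl 4-[(2,2-dimethylpropanoyl)oxy]-5-(3-methylbut-2-en-1-yl)-2-oxo-2H-pyran-3-carboxylate; 19 2-(ethynyloxy)-1-(methoxymethoxy)-3-[(methoxymethoxy)methyl]-5-methylbenzene (1.3 equiv)
Product: 21 methyl 6-{2-(methoxymethoxy)-6-[(methoxymethoxy)methyl]-4-methylphenoxy}-3-(3-methylbut-2-en-1-yl)-2-[(2,2-dimethylpropanoyl)oxy]benzoate, via bridged lactone 20 (not isolated)
Conditions: toluene (degassed), powdered K2CO3 (acid scavenger), base-washed sealed tube, 100 °C
Reagents that add atoms: none
Why: This is an inverse-electron-demand Diels–Alder reaction of an electron-poor 2-pyrone with an ynol ether followed by cycloreversion, the established way from 3-alkoxycarbonyl-2-pyrones and heteroatom-substituted alkynes or ketene acetals to benzoates. The diene C3=C4–C5=C6 of 9 has its LUMO lowered by the lactone carbonyl, the C3 ester and the acyloxy group, with the largest coefficient at C6, while the HOMO of 19 is largest at the terminal CH carbon. Bond formation is therefore asynchronous: the CH carbon bonds to C6 first and the oxygen-bearing carbon then bonds to C3, giving the bridged lactone 20. Ring A is closed by this intermolecular [4+2] cycloaddition, which forms C4–C5 and C6–C1 in ring A numbering, and it becomes a benzene by retro-[4+2] loss of CO2 from 20, so no oxidation is needed. The two bridgehead stereocentres of 20 are racemic and transient and vanish on aromatization, so no stereocentre has to be controlled. The step needs regioselectivity (aryloxy group next to the ester) and chemoselectivity (cycloaddition faster than self-reaction of 19 or acyl transfer from 9). The first follows from the polarity match above; the second is supported by the two ortho substituents that shield the ynol ether, by the absence of a β-hydrogen in an aryl ynol ether, which closes the retro-ene path to a ketene, and by the hindered pivalate. Acid is excluded because ynol ethers add protic partners readily.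

Step 13
Reactants: 21 methyl 6-{2-(methoxymethoxy)-6-[(methoxymethoxy)methyl]-4-methylphenoxy}-3-(3-methylbut-2-en-1-yl)-2-[(2,2-dimethylpropanoyl)oxy]benzoate
Product: 22 methyl 6-[2-hydroxy-6-(hydroxymethyl)-4-methylphenoxy]-3-(3-methylbut-2-en-1-yl)-2-[(2,2-dimethylpropanoyl)oxy]benzoate
Conditions: conc. HCl (5 vol%), MeOH/THF, rt → 35 °C
Reagents that add atoms: none
Why: Acid-catalysed acetal exchange with methanol removes the aryl and the benzylic methoxymethyl groups, and the formaldehyde unit leaves as dimethoxymethane and so cannot attack electron-rich ring B. The C2 oxygen of ring A is still pivaloylated at this point, so there is no free phenol next to the prenyl alkene to close to a chroman; the aryl pivalate and the methyl ester are stable to methanolic HCl.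

Step 14
Reactants: 22 methyl 6-[2-hydroxy-6-(hydroxymethyl)-4-methylphenoxy]-3-(3-methylbut-2-en-1-yl)-2-[(2,2-dimethylpropanoyl)oxy]benzoate
Product: 23 2-hydroxy-6-[2-hydroxy-6-(hydroxymethyl)-4-methylphenoxy]-3-(3-methylbut-2-en-1-yl)benzoic acid (CNP0140656.0)
Conditions: LiOH·H2O (10 equiv), THF/MeOH/H2O (degassed), 50 °C, argon; then cold 1 M HCl to pH 3
Reagents that add atoms: lithium hydroxide, [Li+].[OH-]
Why: Saponification: the aryl pivalate goes first and the ortho-disubstituted methyl benzoate is then hydrolysed by excess hydroxide with gentle heat, possibly assisted by the C2' phenoxide through a transient seven-membered aryl lactone that hydroxide opens. The prenyl alkene, the diaryl ether and the benzylic alcohol are stable to base, and the final acidification is brief, cold and mild.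

## Compound list

1 | methyl 3,3-dimethoxypropanoate | COC(=O)CC(OC)OC | starting material
2 | 1-bromo-3-methylbut-2-ene (prenyl bromide) | CC(C)=CCBr | starting material
3 | methyl 2-(dimethoxymethyl)-5-methylhex-4-enoate (racemic) | COC(=O)C(CC=C(C)C)C(OC)OC | intermediate
4 | 2-(dimethoxymethyl)-5-methylhex-4-enoic acid (racemic) | OC(=O)C(CC=C(C)C)C(OC)OC | intermediate
5 | dimethyl malonate | COC(=O)CC(=O)OC | starting material
6 | 2-(dimethoxymethyl)-1-(1H-imidazol-1-yl)-5-methylhex-4-en-1-one (racemic acyl imidazolide) | COC(OC)C(CC=C(C)C)C(=O)n1ccnc1 | intermediate
7 | dimethyl 2-[2-(dimethoxymethyl)-5-methylhex-4-enoyl]propanedioate (racemic acylmalonate) | COC(=O)C(C(=O)OC)C(=O)C(CC=C(C)C)C(OC)OC | intermediate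
8 | methyl 4-hydroxy-5-(3-methylbut-2-en-1-yl)-2-oxo-2H-pyran-3-carboxylate | COC(=O)C1=C(O)C(CC=C(C)C)=COC1=O | intermediate
9 | methyl 4-[(2,2-dimethylpropanoyl)oxy]-5-(3-methylbut-2-en-1-yl)-2-oxo-2H-pyran-3-carboxylate | COC(=O)C1=C(OC(=O)C(C)(C)C)C(CC=C(C)C)=COC1=O | intermediate
10 | creosol (2-methoxy-4-methylphenol) | COc1cc(C)ccc1O | starting material
11 | 2-hydroxy-3-methoxy-5-methylbenzaldehyde | COc1cc(C)cc(C=O)c1O | intermediate
12 | 2,3-dihydroxy-5-methylbenzaldehyde | O=Cc1cc(C)cc(O)c1O | intermediate
13 | 2-hydroxy-3-(methoxymethoxy)-5-methylbenzaldehyde | COCOc1cc(C)cc(C=O)c1O | intermediate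
14 | trichloroethylene | ClC=C(Cl)Cl | starting material
15 | 2-{[(E)-1,2-dichloroethenyl]oxy}-3-(methoxymethoxy)-5-methylbenzaldehyde | COCOc1cc(C)cc(C=O)c1O/C(Cl)=C\Cl | intermediate
16 | [2-{[(E)-1,2-dichloroethenyl]oxy}-3-(methoxymethoxy)-5-methylphenyl]methanol | COCOc1cc(C)cc(CO)c1O/C(Cl)=C\Cl | intermediate
17 | 2-{[(E)-1,2-dichloroethenyl]oxy}-1-(methoxymethoxy)-3-[(methoxymethoxy)methyl]-5-methylbenzene | COCOCc1cc(C)cc(OCOC)c1O/C(Cl)=C\Cl | intermediate
18 | ({2-(methoxymethoxy)-6-[(methoxymethoxy)methyl]-4-methylphenoxy}ethynyl)lithium (lithium alkynyl ether) | [Li]C#COc1c(OCOC)cc(C)cc1COCOC | intermediate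
19 | 2-(ethynyloxy)-1-(methoxymethoxy)-3-[(methoxymethoxy)methyl]-5-methylbenzene | C#COc1c(OCOC)cc(C)cc1COCOC | intermediate
20 | methyl 8-{2-(methoxymethoxy)-6-[(methoxymethoxy)methyl]-4-methylphenoxy}-6-(3-methylbut-2-en-1-yl)-3-oxo-5-[(2,2-dimethylpropanoyl)oxy]-2-oxabicyclo[2.2.2]octa-5,7-diene-4-carboxylate (racemic bridged lactone) | COC(=O)C12C(=O)OC(C=C1Oc1c(OCOC)cc(C)cc1COCOC)C(CC=C(C)C)=C2OC(=O)C(C)(C)C | intermediate
21 | methyl 6-{2-(methoxymethoxy)-6-[(methoxymethoxy)methyl]-4-methylphenoxy}-3-(3-methylbut-2-en-1-yl)-2-[(2,2-dimethylpropanoyl)oxy]benzoate | CC(C)=CCc1ccc(Oc2c(OCOC)cc(C)cc2COCOC)c(C(=O)OC)c1OC(=O)C(C)(C)C | intermediate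
22 | methyl 6-[2-hydroxy-6-(hydroxymethyl)-4-methylphenoxy]-3-(3-methylbut-2-en-1-yl)-2-[(2,2-dimethylpropanoyl)oxy]benzoate | CC(C)=CCc1ccc(Oc2c(O)cc(C)cc2CO)c(C(=O)OC)c1OC(=O)C(C)(C)C | intermediate
23 | 2-hydroxy-6-[2-hydroxy-6-(hydroxymethyl)-4-methylphenoxy]-3-(3-methylbut-2-en-1-yl)benzoic acid | CC(C)=CCc1ccc(Oc2c(O)cc(C)cc2CO)c(C(=O)O)c1O | target

## Step count and least certain steps

Total: 14 steps. Longest linear sequence: 10 steps (10 to 23, steps 5 to 14); the pyrone branch (steps 1 to 4) joins at step 12.

**Step 12 (key step).** The most likely failure is a mismatch of rates. An aryl ynol ether is a weaker nucleophile than the ynamines and ketene acetals usually paired with such pyrones, so 19 may be consumed by oligomerization or hydration, or 9 may transfer its acyl group, before cycloaddition occurs. The fallback keeps the pyrone cycloaddition for ring A but brings in the C6 oxygen as a phenol and makes the diaryl ether by palladium-catalysed C–O coupling of the Buchwald–Hartwig type. It sets out from 9 and 13 and returns at 22. Heating 9 with 1,1-bis(trimethylsilyloxy)ethene, followed by loss of CO2 and trimethylsilanol and aqueous work-up, should give methyl 6-hydroxy-3-(3-methylbut-2-en-1-yl)-2-[(2,2-dimethylpropanoyl)oxy]benzoate F1. Tf2O and pyridine convert it to methyl 3-(3-methylbut-2-en-1-yl)-2-[(2,2-dimethylpropanoyl)oxy]-6-{[(trifluoromethyl)sulfonyl]oxy}benzoate F2. Coupling with 13 (Pd(OAc)2, t-BuXPhos, K3PO4, toluene, 100 °C) should give methyl 6-[2-formyl-6-(methoxymethoxy)-4-methylphenoxy]-3-(3-methylbut-2-en-1-yl)-2-[(2,2-dimethylpropanoyl)oxy]benzoate F3. NaBH4 reduces the aldehyde to methyl 6-[2-(hydroxymethyl)-6-(methoxymethoxy)-4-methylphenoxy]-3-(3-methylbut-2-en-1-yl)-2-[(2,2-dimethylpropanoyl)oxy]benzoate F4, and the acid conditions of step 13 remove the one acetal to reach 22. The coupling of a hindered, electron-poor phenol is the weak point of this detour, which is why it is the fallback.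

**Step 11.** The most likely failure is loss of the terminal ynol ether during work-up and concentration (acid-catalysed hydration, oligomerization), or metalation next to an acetal oxygen if the alkyllithium is in excess. The fallback isolates a capped, storable alkyne. It sets out from 17 and returns at 19: the lithium species 18 is quenched with Me3SiCl instead of methanol to give trimethyl({2-(methoxymethoxy)-6-[(methoxymethoxy)methyl]-4-methylphenoxy}ethynyl)silane F5, which can be purified and kept. K2CO3 in methanol at 0 °C removes the silyl group immediately before the cycloaddition.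

**Step 3.** The most likely failure is sluggish C-acylation of malonate by the α-branched acyl imidazolide 6, or loss of material in the acid stage by addition of the enol hydroxyl to the prenyl alkene.

**Step 13.** The most likely failure is slow cleavage of the benzylic alkyl acetal, which invites stronger acid and then costs the prenyl alkene (addition of HCl or methanol) or etherifies the benzylic alcohol. The fallback changes the protecting group on the benzylic oxygen to a silyl ether, which leaves under much milder acid together with the aryl acetal. It sets out from 16 and returns at 22. t-BuMe2SiCl and imidazole give tert-butyl({2-[(E)-1,2-dichloroethenyl]oxy-3-(methoxymethoxy)-5-methylphenyl}methoxy)dimethylsilane F6. n-BuLi then methanol give tert-butyl{[2-(ethynyloxy)-3-(methoxymethoxy)-5-methylphenyl]methoxy}dimethylsilane F7. Cycloaddition with 9 as in step 12 gives methyl 6-{2-[(tert-butyldimethylsilyloxy)methyl]-6-(methoxymethoxy)-4-methylphenoxy}-3-(3-methylbut-2-en-1-yl)-2-[(2,2-dimethylpropanoyl)oxy]benzoate F8. Catalytic TsOH in methanol at 0 °C to room temperature should remove both groups.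

**Step 14.** The most likely failure is stalling at the doubly ortho-substituted methyl benzoate once the pivalate is gone and ring A is a phenoxide, with decomposition if the conditions are forced. The fallback uses the neighbouring ring B phenol deliberately. It sets out from 22 and returns at 23: K2CO3 in DMF at 60 to 80 °C should let the C2' phenoxide attack the ester with loss of methanol to give the seven-membered aryl lactone (depsidone) of 22 F9, in which the ring A carbonyl is esterified by the C2' oxygen and all other groups are unchanged. This activated aryl ester and the pivalate are then opened by LiOH at room temperature.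

**Step 7.** The most likely failure is alkylation at the wrong oxygen or at both, which would lead to an isomeric diaryl ether. The fallback protects both oxygens and then frees one. It sets out from 12 and returns at 13. Excess MOMCl and i-Pr2NEt give 2,3-bis(methoxymethoxy)-5-methylbenzaldehyde F10. Only the acetal ortho to the formyl group is then removed; it is the more labile one because the freed phenol is hydrogen-bonded to the carbonyl (catalytic HCl in methanol at 0 °C, stopped at mono-deprotection).

## Further compounds

F1 | step 12 | methyl 6-hydroxy-3-(3-methylbut-2-en-1-yl)-2-[(2,2-dimethylpropanoyl)oxy]benzoate | CC(C)=CCc1ccc(O)c(C(=O)OC)c1OC(=O)C(C)(C)C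
F2 | step 12 | methyl 3-(3-methylbut-2-en-1-yl)-2-[(2,2-dimethylpropanoyl)oxy]-6-{[(trifluoromethyl)sulfonyl]oxy}benzoate | CC(C)=CCc1ccc(OS(=O)(=O)C(F)(F)F)c(C(=O)OC)c1OC(=O)C(C)(C)C
F3 | step 12 | methyl 6-[2-formyl-6-(methoxymethoxy)-4-methylphenoxy]-3-(3-methylbut-2-en-1-yl)-2-[(2,2-dimethylpropanoyl)oxy]benzoate | CC(C)=CCc1ccc(Oc2c(OCOC)cc(C)cc2C=O)c(C(=O)OC)c1OC(=O)C(C)(C)C
F4 | step 12 | methyl 6-[2-(hydroxymethyl)-6-(methoxymethoxy)-4-methylphenoxy]-3-(3-methylbut-2-en-1-yl)-2-[(2,2-dimethylpropanoyl)oxy]benzoate | CC(C)=CCc1ccc(Oc2c(OCOC)cc(C)cc2CO)c(C(=O)OC)c1OC(=O)C(C)(C)C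
F5 | step 11 | trimethyl({2-(methoxymethoxy)-6-[(methoxymethoxy)methyl]-4-methylphenoxy}ethynyl)silane | C[Si](C)(C)C#COc1c(OCOC)cc(C)cc1COCOC
F6 | step 13 | tert-butyl({2-[(E)-1,2-dichloroethenyl]oxy-3-(methoxymethoxy)-5-methylphenyl}methoxy)dimethylsilane | CC(C)(C)[Si](C)(C)OCc1cc(C)cc(OCOC)c1O/C(Cl)=C\Cl
F7 | step 13 | tert-butyl{[2-(ethynyloxy)-3-(methoxymethoxy)-5-methylphenyl]methoxy}dimethylsilane | CC(C)(C)[Si](C)(C)OCc1cc(C)cc(OCOC)c1OC#C
F8 | step 13 | methyl 6-{2-[(tert-butyldimethylsilyloxy)methyl]-6-(methoxymethoxy)-4-methylphenoxy}-3-(3-methylbut-2-en-1-yl)-2-[(2,2-dimethylpropanoyl)oxy]benzoate | CC(C)=CCc1ccc(Oc2c(OCOC)cc(C)cc2CO[Si](C)(C)C(C)(C)C)c(C(=O)OC)c1OC(=O)C(C)(C)C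
F9 | step 14 | seven-membered aryl lactone (depsidone) of 22: ring A carbonyl esterified by the C2' oxygen of ring B, with hydroxymethyl, methyl, prenyl and pivaloyloxy groups unchanged | CC(C)=CCc1ccc2c(c1OC(=O)C(C)(C)C)C(=O)Oc1cc(C)cc(CO)c1O2
F10 | step 7 | 2,3-bis(methoxymethoxy)-5-methylbenzaldehyde | COCOc1cc(C)cc(C=O)c1OCOC
A1 | alternative 1 | 1-[3-(methoxymethoxy)-4-(3-methylbut-2-en-1-yl)phenoxy]pent-3-yn-2-one | CC#CC(=O)COc1ccc(CC=C(C)C)c(OCOC)c1
A2 | alternative 1 | methyl pyruvate | CC(=O)C(=O)OC
A3 | alternative 1 | methyl 3-hydroxy-2-[3-(methoxymethoxy)-4-(3-methylbut-2-en-1-yl)phenoxy]-5-methylbenzoate | COC(=O)c1cc(C)cc(O)c1Oc1ccc(CC=C(C)C)c(OCOC)c1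
A4 | alternative 2 | 4-(3-methylbut-2-en-1-yl)cyclobut-2-en-1-one (racemic) | O=C1C=CC1CC=C(C)C
A5 | alternative 2 | tert-butyl[(3-{2-(methoxymethoxy)-6-[(methoxymethoxy)methyl]-4-methylphenoxy}prop-2-yn-1-yl)oxy]dimethylsilane | CC(C)(C)[Si](C)(C)OCC#COc1c(OCOC)cc(C)cc1COCOC
A6 | alternative 2 | 2-[(tert-butyldimethylsilyloxy)methyl]-3-{2-(methoxymethoxy)-6-[(methoxymethoxy)methyl]-4-methylphenoxy}-6-(3-methylbut-2-en-1-yl)phenol | CC(C)=CCc1ccc(Oc2c(OCOC)cc(C)cc2COCOC)c(CO[Si](C)(C)C(C)(C)C)c1O
A7 | alternative 3 | 3-(methoxymethoxy)-4-(3-methylbut-2-en-1-yl)-2-(trimethylsilyl)phenyl trifluoromethanesulfonate | CC(C)=CCc1ccc(OS(=O)(=O)C(F)(F)F)c([Si](C)(C)C)c1OCOC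
A8 | alternative 3 | 2-(methoxymethoxy)-6-[(methoxymethoxy)methyl]-4-methylphenol | COCOCc1cc(C)cc(OCOC)c1O
A9 | alternative 3 | carbon dioxide | O=C=O
A10 | alternative 3 | 2-(methoxymethoxy)-6-{2-(methoxymethoxy)-6-[(methoxymethoxy)methyl]-4-methylphenoxy}-3-(3-methylbut-2-en-1-yl)benzoic acid | CC(C)=CCc1ccc(Oc2c(OCOC)cc(C)cc2COCOC)c(C(=O)O)c1OCOC
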